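The data were computed with made-up constants, noise included.

- Late in the zeta run, which is the flask asked about, the reading of complex with three exchanged was falling, so I asked how far that level stood below what the charges allow.

| setting | zeta | epsilon | flask |
|---|---|---|---|
| starting complex | 0.020 M | 0.020 M | 0.020 M |
| incoming ligand | 0.050 M | 0.050 M | 0.0500 M |
| temperature | 60 °C | 66 °C | 60 °C |
| remark | the very flask that is asked about, followed so far | run made earlier |  |
| time |  |  | 3.0 d |

| run | time / h | complex with three exchanged / % | starting complex / % |
|---|---|---|---|
| zeta | 4.00 | 43.0 | 23.0 |
| zeta | 10.0 | 43.7 | 16.8 |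
| zeta | 20.0 | 43.2 | 12.5 |
| zeta | 30.0 | 42.1 | 10.8 |
| zeta | 40.0 | 41.5 | 9.4 |
| epsilon | 4.00 | 42.0 | 19.1 |
| epsilon | 10.0 | 42.3 | 13.4 |
| epsilon | 20.0 | 39.8 | 9.6 |
| epsilon | 30.0 | 39.9 | 8.1 |
| epsilon | 40.0 | 37.7 | 6.4 |

(scatter of a reading: 0.3 percentage points)

- what is taken out of complex with three exchanged is counted as made
- additions bring no volume worth counting

- Wednesday's: change nothing and wait 20 h more
- Sunday's: at 3.0 d take out 90% of the complex with three exchanged then present, then wait 20 h
- Saturday's: at 3.0 d raise the temperature by 20 K, then wait 20 h
- Tuesday's: at 3.0 d add incoming ligand, 100% of the amount charged, then wait 20 h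

- complex with three exchanged, in percent of the starting complex first charged, at 3.0 d
- the remedy with the largest gain of complex with three exchanged, or "none" below 2 percentage points (Wednesday's / Sunday's / Saturday's / Tuesday's / none)
- complex with three exchanged present, with what was taken out counted in, in percent of the starting complex first charged, after Wednesday's
- complex with three exchanged present, with what was taken out counted in, in percent of the starting complex first charged, after Saturday's

- I began with the main step by itself: each starting complex takes up 3 incoming ligand, but the flask holds 2.50 of ligand per complex, so incoming ligand is the limiting reagent for this product. That gives 83.3%, the ligand ceiling: the share of the charged starting complex that could stand as complex with three exchanged if the incoming ligand went nowhere else.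
- Then I added one process, some step that takes this product away. The highest zeta reading, 43.7%, is 52.5% of the ceiling, and by 40.0 h the level had lost 2.2 percentage points, well over the scatter. Carrying that fall straight on, I reckoned 39.2% at 3.0 d and 37.7% after 20 h more.
- Then came the rest, by the balance of starting complex: at 40.0 h zeta shows 41.5% of product and 9.4% of starting complex, so 49.1% sat in forms nobody read, more than the product.
- The zeta level stood far below the ceiling, so I expected little from Tuesday's. The hotter epsilon run read lower at 40.0 h, 37.7%, so I expected little from Saturday's either, and I chose Sunday's.
- The forecast gave 39.5%, 38.3% after Wednesday's and 28% after Saturday's, and it chose Sunday's: “Removal stops the loss”. My two figures lie just below its first two.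
- The flask gave 39.3% at 3.0 d, 38.4% after Wednesday's and 32.4% after Saturday's, and the best remedy is Sunday's, with a gain of 13 points where the forecast had guessed about 3. At 72.0 h, 28.0% of the charged incoming ligand was still free in the flask. The product stood at 47.2% of the ligand ceiling, and Tuesday's, which lifts the ligand reckoning to 167%, above the whole charge, moved the product by −7.2 points.

    starting complex + incoming ligand ⇌ leaving ligand + complex with one exchanged (K = 0.690, k = 0.0420 /M/s, Ea = 44.0 kJ/mol, ΔH = −35.0 kJ/mol)
    complex with one exchanged + incoming ligand ⇌ leaving ligand + complex with two exchanged (K = 8.06, k = 0.0192 /M/s, Ea = 49.0 kJ/mol, ΔH = −13.0 kJ/mol)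
    complex with two exchanged + incoming ligand ⇌ leaving ligand + complex with three exchanged (K = 18.0, k = 0.0853 /M/s, Ea = 47.0 kJ/mol, ΔH = −15.0 kJ/mol)
    complex with three exchanged + incoming ligand ⇌ leaving ligand + complex with four exchanged (K = 0.809, k = 0.0510 /M/s, Ea = 76.0 kJ/mol, ΔH = −17.0 kJ/mol)
    2 starting complex → homo dimer (k = 0.00190 /M/s, Ea = 83.0 kJ/mol)
    (constants at 60 °C)

- For the neighbour charged with 0.0050 M of starting complex, the ligand ceiling reckons to 333%, above the whole charge, so the ligand balance sets no bar there. The computed neighbour holds 39.7% of complex with three exchanged at 72.0 h, and more as complex with four exchanged, 58.3%.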